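**The pitfall.** I could have read Z as a product that more time would raise, but in both runs below it levelled off while D and L went on growing.

| flask | E | X | remark | time |
|---|---|---|---|---|
| spring | 0.40 M | 1 equiv | run made earlier |  |
| winter | 1.6 M | 1 equiv | run made earlier |  |
| flask | 0.80 M | 1.00 equiv |  | 4.0 h |

- spring (time / h: D / %, Z / %, L / %): 0.667: 1.1, 10.8, 0; 1.33: 2.5, 13.4, 0.1; 2.00: 3.0, 14.2, 2.4; 2.50: 4.5, 14.2, 1.6
- winter (time / h: D / %, Z / %, L / %): 0.667: 2.8, 28.4, 0.6; 1.33: 5.9, 31.1, 2.0; 2.00: 7.9, 30.9, 4.3; 2.50: 9.3, 28.6, 5.4

(readings scatter by 0.5 percentage points)

* how much D the flask holds at 4.0 h, in percent of the E charged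
* how much Z the flask holds at 4.0 h, in percent of the E charged
* how much L the flask holds at 4.0 h, in percent of the E charged



**Turned round.** I asked what Z would need in order to outweigh free E. I treated E + X ⇌ Z as a pre-equilibrium, with D and L having used up X as well as E, so free E and free X share one fraction of their charges. From this I defined the holding constant: the Z share divided by the square of the free share and by the charged [E]. At 2.50 h the spring run's free share was 79.7%, giving 0.559 M⁻¹. The winter run's 56.7% gave 0.556 M⁻¹, at a charge larger by a factor of 4.00. I took the mean, 0.557 M⁻¹. Z outweighs free E where this constant times free [E] passes one. Even on the full charge, the new flask reaches 0.446, which is less than one.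

**Both ends.** For the early end I put the holding constant into this flask as though nothing went on to D, and reckoned a Z share of 25.1%; that is an estimate and not a ceiling, since the constant was read from runs already losing Z to D and L. At the late end, the last readings gave D + L formed at 0.189 h⁻¹ times Z. Joining the two ends, I let Z stand at its final share for 4.0 h. That left a free share of 66.0%, Z at 19.4% and D + L at 14.6%. I left the split between D and L open.

**The forecast.** It gave D 7.2%, Z 19% and L 6.3%, with the remark: “The D/L split is the least certain part”.

**The result.** The flask holds D 8.75%, Z 18.9% and L 8.04%.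

    E + X ⇌ Z (K = 0.650 M⁻¹, k = 0.668 M⁻¹ h⁻¹)
    Z → D (k = 0.218 h⁻¹)
    D ⇌ L (K = 2.30, k = 0.556 h⁻¹)

At 0.547 h Z fell back 4.7 times faster than it went on, and at 4.00 h the relaxation half-life of 0.404 h was short against the 4.0 h of the run. With 64% of E free, the holding constant gives this flask 18.4% of Z against the 18.9% it holds. The neighbour charged with 0.20 M of E has 86% free, which gives 8.24% of Z, and it holds 8.08%.

The data were computed for an exercise, and the scatter is random.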